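| flask | substrate | acid | temperature | remark | time |
|---|---|---|---|---|---|
| spring | 0.15 M | 2.2 mM | −10 °C | run made earlier |  |
| summer | 0.15 M | 6.9 mM | 15 °C | run made earlier |  |
| dusk | 0.12 M | 4.5 mM | −10 °C | run made earlier |  |
| cedar | 0.15 M | 4.50 mM |  | at 35 °C until 25 min, from then on at −5 °C | 2.0 h |
| maple | 0.10 M | 1.50 mM |  | at 35 °C throughout | 2.0 h |

| run | time / h | product / % | substrate / % |
|---|---|---|---|
| spring | 1.50 | 1.2 | 100.1 |
| spring | 2.50 | 0.5 | 98.2 |
| spring | 3.00 | 0 | 99.5 |
| spring | 5.00 | 1.9 | 98.6 |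
| spring | 8.00 | 2.0 | 98.0 |
| spring | 12.0 | 3.3 | 96.2 |
| spring | 20.0 | 4.8 | 94.8 |
| summer | 0.417 | 4.1 | 96.3 |
| summer | 0.667 | 5.5 | 93.8 |
| summer | 0.833 | 8.8 | 93.1 |
| summer | 1.33 | 12.8 | 87.6 |
| summer | 2.50 | 21.4 | 78.5 |
| summer | 4.00 | 32.6 | 66.9 |
| summer | 5.00 | 39.4 | 60.4 |
| dusk | 4.00 | 2.1 | 98.3 |
| dusk | 8.00 | 4.4 | 95.7 |
| dusk | 12.0 | 5.5 | 93.2 |
| dusk | 15.0 | 7.3 | 92.2 |
| dusk | 20.0 | 8.9 | 90.7 |

(readings scatter by 0.5 percentage points)

- acid is the free proton; pH is minus the decimal logarithm of its molar concentration

- the winner by amount of product, in percent of the substrate charged; "neither" if no more than 2 percentage points parts them (cedar / maple / neither)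
- how much product is there at the end, in percent of the substrate charged: cedar
- how much product is there at the end, in percent of the substrate charged: maple

1. I start from the amounts. In cedar, c_acid is 4.50 mM against 0.15 M of substrate. Yet in the summer run the product reaches 8.57 times c_acid by 5.00 h. So the acid is not used up; it acts as a catalyst.

2. The spring and dusk runs share −10 °C. Dusk's −ln(c_substrate/charge) at 20.0 h reads 1.83 times spring's, for 2.05 times the acid. So I take −ln(c_substrate/charge) to grow with c_acid × time: pseudo-first-order at fixed acid.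

3. Per acid and hour, the summer run reads 13.5 times the dusk run. So I count acid-hours at 35 °C and drop cedar's at −5 °C.

4. Both flasks then share one rate constant, and it cancels. Maple's acid-hours over cedar's give 1.60, the hot dose ratio. It is the factor between their values of −ln(c_substrate/charge). Above one, it says maple.

5. The forecast says maple, with cedar 15.8% (14% to 17.8%) and maple 22.4% (19.8% to 25.2%): “Doubling the acid doubles k, so the rate is first order in acid”. My ratio, put on its cedar, gives maple 24.1%, a little above its figure.

6. The flasks give maple: cedar 16.6%, maple 29.5%, which is above the forecast's range.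

    weak acid ⇌ conjugate base + acid, settled at all times (K = 1.30 × 10⁻⁹ M, ΔH = 5.00 kJ mol⁻¹)
    substrate → weak acid + product (k = 1.70 × 10⁻⁵ s⁻¹, Ea = 104 kJ mol⁻¹)
    weak acid → by-product carried off (k = 1.40 × 10⁻⁴ s⁻¹, Ea = 98.0 kJ mol⁻¹)
    substrate + acid → weak acid + acid + product (k = 0.0210 L mol⁻¹ s⁻¹, Ea = 63.0 kJ mol⁻¹)
    (constants at 35 °C)

The measured factor is 1.93, against a hot dose ratio of 1.60, so one number was not quite enough. Part of the gap comes from the conversion of substrate into weak acid + product, which needs no acid: struck out, it costs maple 9.2 percentage points and cedar 2.2 points. Held at 35 °C, cedar gives 55.2%, so the change of temperature is the largest single effect on cedar. Cedar's neighbour with 0.018 M of acid has 4.00 times cedar's dose, gives 47.7% of product, and its measured factor over cedar is 3.57.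

The runs are calculated from invented constants; the scatter is artificial.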